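**Retrosynthetic overview**

1. Target 16, (2S)-6-geranyl-5,7-dihydroxy-3′,4′-dimethoxyflavanone, is cut (after loss of two MOM acetals) at C1′–C2 between ring B and ring C. This gives (3,4-dimethoxyphenyl)boronic acid 14 and the flat, achiral 6-geranyl-5,7-bis(methoxymethoxy)chromone 13. An enantioselective rhodium-catalysed 1,4-arylation joins them, turns the chromone into the flavanone and creates the only stereocentre in one operation.
2. The feature that makes this possible is the O1–C2=C3–C4=O vinylogous ester of ring C of 13. C2 is an unsubstituted, planar, prochiral β-carbon; the catalyst alone tells its two faces apart, and the C3 enolate is simply protonated.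
3. Ring C of 13 comes from salicylaldehyde 9 by ethynyl addition, oxidation and 6-endo-dig oxa-Michael closure through the only free phenol.
4. The C6-versus-C8 problem is removed by symmetry. Geranyl is placed by directed ortho-metalation between the two OMOM groups of a silylated phloroglucinol; the two carbons ortho to the unique oxygen are then homotopic, so ring C can only form with geranyl at C6.
5. Order of rings: ring A is bought (phloroglucinol 1), ring C is closed in step 7, ring B is attached in step 8; step 9 only removes the acetals.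

Key step: step 8

Assumption: the stereocentre is read as (2S) and the side chain as geranyl = (2E)-3,7-dimethylocta-2,6-dien-1-yl (MOM = methoxymethyl, TIPS = triisopropylsilyl). The (S)-bisphosphine (S)-MeO-F12-BIPHEP, i.e. (S)-2,2′-bis[bis(3,4,5-trifluorophenyl)phosphino]-6,6′-dimethoxy-1,1′-biphenyl, is assumed to show the same sense of induction with the chromone as with 2-cyclohexenone; its mirror image would be used if a trial run showed the opposite sense.

**Route**

Step 1
Reactants: 1 phloroglucinol (benzene-1,3,5-triol)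
Product: 2 3,5-bis(methoxymethoxy)phenol
Conditions: MOMCl (2.0 equiv), i-Pr2NEt, DMF/CH2Cl2, 0 °C to rt; chromatography
Reagents that add atoms: chloromethyl methyl ether (MOMCl), COCCl
Why: Base-mediated O-alkylation of phenols (acetal formation); the three hydroxyls of 1 are equivalent, so two equivalents of MOMCl should give the bis-acetal as the main product beside mono- and tris-ethers that are removed by chromatography, and no regiochemical question arises.

Step 2
Reactants: 2 3,5-bis(methoxymethoxy)phenol
Product: 3 [3,5-bis(methoxymethoxy)phenoxy]tri(propan-2-yl)silane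
Conditions: TIPSCl, imidazole, DMF, rt
Reagents that add atoms: chlorotri(propan-2-yl)silane (TIPSCl), CC(C)[Si](Cl)(C(C)C)C(C)C
Why: Standard silylation of a phenol; the bulky silyl ether survives n-BuLi, does not direct metalation and shields both ring positions next to it.

Step 3
Reactants: 3 [3,5-bis(methoxymethoxy)phenoxy]tri(propan-2-yl)silane; 4 geranyl bromide
Product: 6 [4-geranyl-3,5-bis(methoxymethoxy)phenoxy]tri(propan-2-yl)silane, via aryllithium 5 (not isolated)
Conditions: n-BuLi, THF, 0 °C; then CuBr·SMe2 (10 mol %), 4, −78 °C to rt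
Reagents that add atoms: none
Why: Directed ortho-metalation followed by copper-catalysed allylic substitution; the C–H between the two chelating OMOM groups is by far the most acidic ring position, and the aryl nucleophile should attack the primary carbon of 4 in SN2 fashion, so the (2E)-alkene is carried over unchanged.

Step 4
Reactants: 6 [4-geranyl-3,5-bis(methoxymethoxy)phenoxy]tri(propan-2-yl)silane
Product: 7 4-geranyl-3,5-bis(methoxymethoxy)phenol
Conditions: TBAF, THF, 0 °C
Reagents that add atoms: none
Why: Fluoride-mediated cleavage of an aryl silyl ether, driven by the Si–F bond, to which acetals and isolated alkenes are inert.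

Step 5
Reactants: 7 4-geranyl-3,5-bis(methoxymethoxy)phenol
Product: 9 3-geranyl-6-hydroxy-2,4-bis(methoxymethoxy)benzaldehyde, via hydroxymethylphenol 8 (not isolated)
Conditions: MgCl2, Et3N, (CH2O)n, MeCN, reflux; aq. NH4Cl
Reagents that add atoms: paraformaldehyde (as formaldehyde), C=O
Why: Magnesium-mediated ortho-specific formylation of a phenol (Casnati–Skattebøl reaction), in which the magnesium phenoxide delivers formaldehyde to the ortho carbon and a second formaldehyde oxidises the benzylic alkoxide by hydride transfer; the para position is blocked and the two ortho positions of 7 are homotopic, so only one aldehyde can form.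

Step 6
Reactants: 9 3-geranyl-6-hydroxy-2,4-bis(methoxymethoxy)benzaldehyde; 10 ethynylmagnesium bromide
Product: 11 rac-1-[3-geranyl-6-hydroxy-2,4-bis(methoxymethoxy)phenyl]prop-2-yn-1-ol
Conditions: HC≡CMgBr (3 equiv), THF, 0 °C to rt; aq. NH4Cl
Reagents that add atoms: none
Why: Grignard 1,2-addition to an aldehyde, the first equivalent being spent on the phenol; the carbinol centre forms as a racemate, which is of no consequence because it is oxidised away in step 7.

Step 7
Reactants: 11 rac-1-[3-geranyl-6-hydroxy-2,4-bis(methoxymethoxy)phenyl]prop-2-yn-1-ol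
Product: 13 6-geranyl-5,7-bis(methoxymethoxy)-4H-chromen-4-one, via ynone 12 (not isolated)
Conditions: MnO2, CH2Cl2, rt; filter; then K2CO3, acetone, rt
Reagents that add atoms: none
Why: MnO2 oxidation of a benzylic propargylic alcohol to ynone 12, then base-mediated intramolecular oxa-Michael addition of the only free phenoxide to the terminal alkyne carbon (6-endo-dig), which closes ring C; because this oxygen lies para to the geranyl group, the side chain is fixed at C6.

Step 8
Reactants: 13 6-geranyl-5,7-bis(methoxymethoxy)-4H-chromen-4-one; 14 (3,4-dimethoxyphenyl)boronic acid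
Product: 15 (2S)-2-(3,4-dimethoxyphenyl)-6-geranyl-5,7-bis(methoxymethoxy)-2,3-dihydro-4H-chromen-4-one
Conditions: [Rh(OH)(cod)]2 (2.5 mol %), (S)-MeO-F12-BIPHEP (5.5 mol %), 14 (2 equiv), toluene/H2O (10:1), 50 °C
Reagents that add atoms: none
Why: Hayashi–Miyaura asymmetric 1,4-addition: the aryl group of 14 is transmetalated to the hydroxo complex of monovalent rhodium, the C2=C3 alkene of 13 binds, and syn-carborhodation places the aryl group on C2 and rhodium on C3 as an oxa-π-allyl enolate, which water protonates at C3 with return of the Rh–OH species. The closest known reaction type is the rhodium/chiral bisphosphine-catalysed addition of arylboronic acids to cyclic enones and to 4H-chromen-4-ones, which gives flavanones directly. No ring is closed; ring C is already in place and only changes from chromenone to chromanone. The single new stereocentre C2 is set by the catalyst alone: the planar chromone offers two enantiotopic faces, and the (S)-bisphosphine is expected, by analogy with 2-cyclohexenone, to expose the Re face of C2 (ranked O1 > C3 > H), which gives (2S). The step needs 1,4- over 1,2-addition, enantioface selectivity, no insertion into the geranyl alkenes and no opening of ring C: the first two are properties of the catalyst, unactivated trisubstituted alkenes do not insert into aryl–rhodium bonds, and the base-free aqueous medium with both phenols masked as acetals protonates the enolate before β-elimination of the aryloxide can open the ring. The electron-poor phosphine is chosen because the 5,7-dioxygenated chromone is an electron-rich, sluggish acceptor.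

Step 9
Reactants: 15 (2S)-2-(3,4-dimethoxyphenyl)-6-geranyl-5,7-bis(methoxymethoxy)-2,3-dihydro-4H-chromen-4-one
Product: 16 (2S)-2-(3,4-dimethoxyphenyl)-6-geranyl-5,7-dihydroxy-2,3-dihydro-4H-chromen-4-one
Conditions: aq. HCl (3 M), MeOH, 40 °C
Reagents that add atoms: none
Why: Acid-catalysed acetal exchange with methanol removes both MOM groups; under mildly acidic, base-free conditions the trisubstituted alkenes should not be protonated appreciably and ring C should not open by retro-oxa-Michael reaction, so the (2S) centre and the (2E)-alkene are retained.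

**Compound list**

1 | benzene-1,3,5-triol (phloroglucinol) | Oc1cc(O)cc(O)c1 | starting material
2 | 3,5-bis(methoxymethoxy)phenol | COCOc1cc(O)cc(OCOC)c1 | intermediate
3 | [3,5-bis(methoxymethoxy)phenoxy]tri(propan-2-yl)silane | COCOc1cc(OCOC)cc(O[Si](C(C)C)(C(C)C)C(C)C)c1 | intermediate
4 | geranyl bromide, (2E)-1-bromo-3,7-dimethylocta-2,6-diene | BrC/C=C(\C)CCC=C(C)C | starting material
5 | {2,6-bis(methoxymethoxy)-4-[tri(propan-2-yl)silyloxy]phenyl}lithium (formed in the flask) | [Li]c1c(OCOC)cc(O[Si](C(C)C)(C(C)C)C(C)C)cc1OCOC | intermediate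
6 | {4-[(2E)-3,7-dimethylocta-2,6-dien-1-yl]-3,5-bis(methoxymethoxy)phenoxy}tri(propan-2-yl)silane | COCOc1cc(O[Si](C(C)C)(C(C)C)C(C)C)cc(OCOC)c1C/C=C(\C)CCC=C(C)C | intermediate
7 | 4-[(2E)-3,7-dimethylocta-2,6-dien-1-yl]-3,5-bis(methoxymethoxy)phenol | COCOc1cc(O)cc(OCOC)c1C/C=C(\C)CCC=C(C)C | intermediate
8 | 4-[(2E)-3,7-dimethylocta-2,6-dien-1-yl]-2-(hydroxymethyl)-3,5-bis(methoxymethoxy)phenol (formed in the flask as its magnesium salt) | OCc1c(O)cc(OCOC)c(C/C=C(\C)CCC=C(C)C)c1OCOC | intermediate
9 | 3-[(2E)-3,7-dimethylocta-2,6-dien-1-yl]-6-hydroxy-2,4-bis(methoxymethoxy)benzaldehyde | O=Cc1c(O)cc(OCOC)c(C/C=C(\C)CCC=C(C)C)c1OCOC | intermediate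
10 | ethynylmagnesium bromide | C#C[Mg]Br | starting material
11 | rac-1-{3-[(2E)-3,7-dimethylocta-2,6-dien-1-yl]-6-hydroxy-2,4-bis(methoxymethoxy)phenyl}prop-2-yn-1-ol | C#CC(O)c1c(O)cc(OCOC)c(C/C=C(\C)CCC=C(C)C)c1OCOC | intermediate
12 | 1-{3-[(2E)-3,7-dimethylocta-2,6-dien-1-yl]-6-hydroxy-2,4-bis(methoxymethoxy)phenyl}prop-2-yn-1-one (formed in the flask) | C#CC(=O)c1c(O)cc(OCOC)c(C/C=C(\C)CCC=C(C)C)c1OCOC | intermediate
13 | 6-[(2E)-3,7-dimethylocta-2,6-dien-1-yl]-5,7-bis(methoxymethoxy)-4H-chromen-4-one | O=c1ccoc2cc(OCOC)c(C/C=C(\C)CCC=C(C)C)c(OCOC)c12 | intermediate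
14 | (3,4-dimethoxyphenyl)boronic acid | COc1ccc(B(O)O)cc1OC | starting material
15 | (2S)-2-(3,4-dimethoxyphenyl)-6-[(2E)-3,7-dimethylocta-2,6-dien-1-yl]-5,7-bis(methoxymethoxy)-2,3-dihydro-4H-chromen-4-one | COc1ccc([C@@H]2CC(=O)c3c(cc(OCOC)c(C/C=C(\C)CCC=C(C)C)c3OCOC)O2)cc1OC | intermediate
16 | (2S)-2-(3,4-dimethoxyphenyl)-6-[(2E)-3,7-dimethylocta-2,6-dien-1-yl]-5,7-dihydroxy-2,3-dihydro-4H-chromen-4-one | COc1ccc([C@@H]2CC(=O)c3c(cc(O)c(C/C=C(\C)CCC=C(C)C)c3O)O2)cc1OC | target

**Step count and risks**

Total step count: 9. Longest linear sequence: 9 steps (1 to 16); compounds 4, 10 and 14 are bought.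

Steps most likely to fail:

1. Step 8. The carborhodation of the electron-rich chromone may be slow, so that protodeboronation of 14 wins, or enantiopurity may be lost through reversible opening of ring C of the product. The fallback is the classical chalcone route with resolution; it sets out from 9 and comes back at 15. Methylmagnesium bromide adds to aldehyde 9 to give 1-[3-geranyl-6-hydroxy-2,4-bis(methoxymethoxy)phenyl]ethan-1-ol F1. MnO2 oxidises this to 1-[3-geranyl-6-hydroxy-2,4-bis(methoxymethoxy)phenyl]ethan-1-one F2. Claisen–Schmidt condensation with 3,4-dimethoxybenzaldehyde (KOH, EtOH) gives the (E)-2′-hydroxychalcone F3. NaOAc in refluxing EtOH closes ring C by oxa-Michael addition through the only free phenol to the racemic flavanone F4. Preparative chromatography on a chiral stationary phase then delivers 15.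

2. Step 9. A neighbouring phenol may add to the geranyl alkene under acid (chroman formation), or the flavanone may partly racemise by reversible ring opening during acetal cleavage. The fallback exchanges the protecting groups before the stereocentre exists; it sets out from 13 and comes back at 16. The acetals of 13 are cleaved under aprotic conditions (ZnBr2, n-PrSH, CH2Cl2, 0 °C) to 6-geranyl-5,7-dihydroxy-4H-chromen-4-one F5. TBSOTf and 2,6-lutidine give the bis(tert-butyldimethylsilyl) ether F6. The arylation of step 8 with 14 gives the silylated (2S)-flavanone F7. Et3N·3HF in THF at 0 °C then frees 16 at near-neutral pH.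

3. Step 3. The aryl nucleophile may attack the tertiary end of the allyl system (SN2′) and give the branched isomer, or bromine–lithium exchange with 4 may lead to homocoupling. The fallback reverses the polarity of the coupling partners; it sets out from 3 and comes back at 6. Aryllithium 5 is generated as before and quenched with I2 to give [4-iodo-3,5-bis(methoxymethoxy)phenoxy]tri(propan-2-yl)silane F8. Geranyl bromide 4 is treated with Bu3SnLi to give tributyl[(2E)-3,7-dimethylocta-2,6-dien-1-yl]stannane F9. A Stille coupling of F8 and F9 (Pd2(dba)3, tri(2-furyl)phosphine, LiCl, DMF, 60 °C) should then give 6.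

**Further compounds**

F1 | step 8 | 1-{3-[(2E)-3,7-dimethylocta-2,6-dien-1-yl]-6-hydroxy-2,4-bis(methoxymethoxy)phenyl}ethan-1-ol | CC(O)c1c(O)cc(OCOC)c(C/C=C(\C)CCC=C(C)C)c1OCOC
F2 | step 8 | 1-{3-[(2E)-3,7-dimethylocta-2,6-dien-1-yl]-6-hydroxy-2,4-bis(methoxymethoxy)phenyl}ethan-1-one | CC(=O)c1c(O)cc(OCOC)c(C/C=C(\C)CCC=C(C)C)c1OCOC
F3 | step 8 | (2E)-3-(3,4-dimethoxyphenyl)-1-{3-[(2E)-3,7-dimethylocta-2,6-dien-1-yl]-6-hydroxy-2,4-bis(methoxymethoxy)phenyl}prop-2-en-1-one | COc1ccc(/C=C/C(=O)c2c(O)cc(OCOC)c(C/C=C(\C)CCC=C(C)C)c2OCOC)cc1OC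
F4 | step 8 | rac-2-(3,4-dimethoxyphenyl)-6-[(2E)-3,7-dimethylocta-2,6-dien-1-yl]-5,7-bis(methoxymethoxy)-2,3-dihydro-4H-chromen-4-one | COc1ccc(C2CC(=O)c3c(cc(OCOC)c(C/C=C(\C)CCC=C(C)C)c3OCOC)O2)cc1OC
F5 | step 9 | 6-[(2E)-3,7-dimethylocta-2,6-dien-1-yl]-5,7-dihydroxy-4H-chromen-4-one | O=c1ccoc2cc(O)c(C/C=C(\C)CCC=C(C)C)c(O)c12
F6 | step 9 | 5,7-bis[tert-butyl(dimethyl)silyloxy]-6-[(2E)-3,7-dimethylocta-2,6-dien-1-yl]-4H-chromen-4-one | O=c1ccoc2cc(O[Si](C)(C)C(C)(C)C)c(C/C=C(\C)CCC=C(C)C)c(O[Si](C)(C)C(C)(C)C)c12
F7 | step 9 | (2S)-5,7-bis[tert-butyl(dimethyl)silyloxy]-2-(3,4-dimethoxyphenyl)-6-[(2E)-3,7-dimethylocta-2,6-dien-1-yl]-2,3-dihydro-4H-chromen-4-one | COc1ccc([C@@H]2CC(=O)c3c(cc(O[Si](C)(C)C(C)(C)C)c(C/C=C(\C)CCC=C(C)C)c3O[Si](C)(C)C(C)(C)C)O2)cc1OC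
F8 | step 3 | [4-iodo-3,5-bis(methoxymethoxy)phenoxy]tri(propan-2-yl)silane | COCOc1cc(O[Si](C(C)C)(C(C)C)C(C)C)cc(OCOC)c1I
F9 | step 3 | tributyl[(2E)-3,7-dimethylocta-2,6-dien-1-yl]stannane | CCCC[Sn](CCCC)(CCCC)C/C=C(\C)CCC=C(C)C
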